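**Retrosynthetic overview**

1. Oblongifolin B ⇐ chloride demethylation and desilylation ⇐ C3 lithiation and aroylation of the bicyclic vinylogous methyl ester 30 with acid chloride 33.
2. 30 ⇐ semipinacol ring expansion of the cis-fused bromohydrin 29. The strategy rests on the C1–C8 bond, which joins two fully substituted carbons (prenylated bridgehead C1 and C8Me2) beside the C9 ketone in the ring C9–C1–C8–C7–C6–C5. It is made by moving C8 from the C9 carbinol to C1, which turns the cyclopentane C9–C8–C7–C6–C5 into that six-membered ring.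
3. 29 ⇐ C1 bromination ⇐ intramolecular aldol (C1 to C9) of β-methoxy enone 25 ⇐ methanol addition to ynone 24 ⇐ C5 ethynylation and C5 prenylation of cyclopentanone 13.
4. 13 ⇐ Negishi coupling (geranyl C1'–C2') of a C7–CH2ZnI reagent with (E)-iodide 4 ⇐ copper-catalysed asymmetric conjugate addition and methylation on 2-methylcyclopent-2-en-1-one, which sets C7.
5. Ring order: cyclopentane (from 5), then the six-membered vinylogous-ester ring (aldol, step 12), then expansion of the cyclopentane to the second six-membered ring (step 14); the arene is bought.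

Key step: step 14

Remark: core numbering C1–C9 is used throughout (C9 bridging ketone, C8Me2, C7 geranyl, C5 and C1 prenyl; geranyl = (2E)-3,7-dimethylocta-2,6-dien-1-yl, prenyl = 3-methylbut-2-en-1-yl); it is assumed that O-methylation of a C5-quaternary hydroxy dione would favour the less hindered C2 oxygen, so the C4 methyl ether is placed by methanol addition to an ynone.

**Route**

Step 1
Reactants: 1 5-bromo-2-methylpent-2-ene
Product: 2 6-methylhept-5-en-1-yne
Conditions: LiC≡CH·H2NCH2CH2NH2, DMSO, 10 °C → rt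
Reagents that add atoms: lithium acetylide–ethylenediamine complex, [Li+].[C-]#C.NCCN
Why: SN2 alkylation of an acetylide by a primary homoallylic bromide in a dipolar aprotic solvent, with no stereocentre involved.

Step 2
Reactants: 2 6-methylhept-5-en-1-yne
Product: 4 (1E)-1-iodo-2,6-dimethylhepta-1,5-diene, via alkenylalane 3 (not isolated)
Conditions: AlMe3 (2 equiv), Cp2ZrCl2 (0.2 equiv), CH2Cl2, 0 °C → rt; then I2, THF, −30 → 0 °C
Reagents that add atoms: trimethylaluminium, C[Al](C)C; iodine, II
Why: Zirconium-catalysed carboalumination of the terminal alkyne (Negishi methylalumination) adds methyl and aluminium syn with methyl on the internal carbon, and iodinolysis with retention should give the E alkenyl iodide while the trisubstituted alkene stays untouched.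

Step 3
Reactants: 5 2-methylcyclopent-2-en-1-one; 6 (chloromethyl)dimethyl(propan-2-yloxy)silane
Product: 9 (3R)-3-{[dimethyl(propan-2-yloxy)silyl]methyl}-2,2-dimethylcyclopentan-1-one, via Grignard reagent 7 (not isolated), via magnesium enolate 8 (not isolated)
Conditions: Mg, Et2O, reflux (6 → 7); then 5, Cu(OTf)2 (3 mol %), chiral imidazolinium salt as carbene precursor (4 mol %), Et2O, −30 °C; then MeI, DMPU, −30 °C → rt
Reagents that add atoms: iodomethane, CI
Why: Copper-catalysed asymmetric conjugate addition of a Grignard reagent to an α-substituted cyclic enone sets C7 (ligand enantiomer chosen for the R product), and C-methylation of the regiodefined magnesium enolate (enolate trapping) creates the gem-dimethyl carbon C8, which is not stereogenic.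

Step 4
Reactants: 9 (3R)-3-{[dimethyl(propan-2-yloxy)silyl]methyl}-2,2-dimethylcyclopentan-1-one
Product: 10 (3R)-3-(hydroxymethyl)-2,2-dimethylcyclopentan-1-one
Conditions: 30% H2O2, KF, KHCO3, THF/MeOH, rt
Reagents that add atoms: hydrogen peroxide, OO
Why: Tamao oxidation of the alkoxysilane (peroxide attack at silicon, 1,2-shift of CH2 from silicon to oxygen) leaves C7 untouched, and the mildly basic peroxide should not cause Baeyer–Villiger oxidation of the hindered ketone.

Step 5
Reactants: 10 (3R)-3-(hydroxymethyl)-2,2-dimethylcyclopentan-1-one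
Product: 11 (3R)-3-(iodomethyl)-2,2-dimethylcyclopentan-1-one
Conditions: I2, PPh3, imidazole, CH2Cl2, 0 °C → rt
Reagents that add atoms: iodine, II
Why: Appel-type iodination of a primary alcohol through its alkoxyphosphonium salt, with C7 not involved.

Step 6
Reactants: 11 (3R)-3-(iodomethyl)-2,2-dimethylcyclopentan-1-one; 4 (1E)-1-iodo-2,6-dimethylhepta-1,5-diene
Product: 13 (3S)-3-[(2E)-3,7-dimethylocta-2,6-dien-1-yl]-2,2-dimethylcyclopentan-1-one, via alkylzinc iodide 12 (not isolated)
Conditions: Zn dust (activated), LiCl, THF, 40 °C; then 4, PdCl2(dppf) (5 mol %), THF, 50 °C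
Reagents that add atoms: none
Why: Zinc insertion into the primary iodide gives an organozinc that tolerates the ketone, and Negishi sp3–sp2 coupling with the alkenyl iodide proceeds with retention of the E geometry to complete the geranyl chain.

Step 7
Reactants: 13 (3S)-3-geranyl-2,2-dimethylcyclopentan-1-one; 14 1-bromo-3-methylbut-2-ene (prenyl bromide)
Product: 16 3-geranyl-2,2-dimethyl-5-prenylcyclopentan-1-one (C7 as in 13; C5 epimers), via lithium enolate 15 (not isolated)
Conditions: LiN(iPr)2, THF, −78 °C; then 14, −78 → 0 °C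
Reagents that add atoms: none
Why: Enolate alkylation is regiospecific because C5 is the only enolisable position (C8 is quaternary), and the C5 epimer ratio does not matter since C5 is enolised again in step 8.

Step 8
Reactants: 16 3-geranyl-2,2-dimethyl-5-prenylcyclopentan-1-one; 17 1-[(trimethylsilyl)ethynyl]-1,2-benziodoxol-3(1H)-one
Product: 19 5-ethynyl-3-geranyl-2,2-dimethyl-5-prenylcyclopentan-1-one (ethynyl trans and prenyl cis to geranyl), via potassium enolate 18 (not isolated)
Conditions: KOtBu, THF, 0 °C; then 17, Bu4NF, −78 °C → rt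
Reagents that add atoms: none
Why: Electrophilic α-alkynylation of a ketone enolate by an ethynylbenziodoxolone (addition to the alkynyl iodane, loss of 2-iodobenzoate, 1,2-shift in the carbene) builds the quaternary C5, the ethynyl group being expected to enter anti to the C7 geranyl group so that prenyl and geranyl end up cis.

Step 9
Reactants: 20 N-methoxy-N-methylacetamide; 14 1-bromo-3-methylbut-2-ene
Product: 22 N-methoxy-N,5-dimethylhex-4-enamide, via lithium enolate 21 (not isolated)
Conditions: LiN(iPr)2, THF, −78 °C; then 14, −78 → 0 °C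
Reagents that add atoms: none
Why: Alkylation of a Weinreb amide enolate with an allylic bromide, with no stereocentre formed.

Step 10
Reactants: 19 5-ethynyl-3-geranyl-2,2-dimethyl-5-prenylcyclopentan-1-one; 22 N-methoxy-N,5-dimethylhex-4-enamide
Product: 24 3-geranyl-2,2-dimethyl-5-(7-methyl-3-oxooct-6-en-1-yn-1-yl)-5-prenylcyclopentan-1-one, via lithium acetylide 23 (not isolated)
Conditions: LiN(iPr)2, THF, −78 °C; then 22, −78 → 0 °C
Reagents that add atoms: none
Why: Acylation of a lithium acetylide by a Weinreb amide stops at the ynone through the chelated tetrahedral intermediate, while the C9 ketone has no α-hydrogen and is shielded by two quaternary carbons.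

Step 11
Reactants: 24 ynone
Product: 25 3-geranyl-5-[(1E)-1-methoxy-7-methyl-3-oxoocta-1,6-dien-1-yl]-2,2-dimethyl-5-prenylcyclopentan-1-one
Conditions: NaOMe (0.1 equiv), MeOH, 0 °C → rt
Reagents that add atoms: methanol, CO
Why: Base-catalysed conjugate addition of methanol to the ynone puts the methoxy group on C4 without ambiguity, and protonation of the allenolate on the side of the small methoxy group (away from quaternary C5) should give the E isomer, in which C5 and the C2 acyl group are cis as ring closure requires.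

Step 12
Reactants: 25 β-methoxy enone
Product: 27 cis-fused ketol 7a-hydroxy-4-methoxy-1,1-dimethyl-2-geranyl-3a,7-diprenyl-1,2,3,3a,7,7a-hexahydro-6H-inden-6-one (C1 epimers), via lithium enolate 26 (not isolated)
Conditions: LiN(iPr)2 (1.1 equiv), THF, −78 → −20 °C
Reagents that add atoms: none
Why: Kinetic α'-deprotonation of the vinylogous ester at C1 (no other enolate can form) and intramolecular aldol addition to the C9 ketone (6-enolendo-exo-trig) give the ketol, which must be cis-fused (OH cis to the C5 prenyl) because C1 can reach C9 only from the face that carries C4; the C1 epimer ratio is immaterial.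

Step 13
Reactants: 27 cis-fused ketol
Product: 29 cis-fused bromohydrin 7-bromo-7a-hydroxy-4-methoxy-1,1-dimethyl-2-geranyl-3a,7-diprenyl-1,2,3,3a,7,7a-hexahydro-6H-inden-6-one (C1 Br cis to C9 OH and to C5 prenyl; C7 geranyl cis to C5 prenyl), via dilithium alkoxide enolate 28 (not isolated)
Conditions: LiN(iPr)2 (2.2 equiv), THF, −78 → −40 °C; then N-bromosuccinimide, −78 °C
Reagents that add atoms: N-bromosuccinimide, O=C1CCC(=O)N1Br
Why: Electrophilic α-bromination of the ketone enolate should occur at C1 on the face syn to the C9 oxygen, because the other face of the nearly planar dienolate ring is covered by the fused cyclopentane and its C8 gem-dimethyl group, so Br ends up cis to OH and anti to the C9–C8 bond.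

Step 14
Reactants: 29 cis-fused bromohydrin
Product: 30 4-methoxy-8,8-dimethyl-7-geranyl-1,5-diprenylbicyclo[3.3.1]non-3-ene-2,9-dione (C7 geranyl equatorial and trans to the C2–C4 bridge)
Conditions: AgBF4 (3 equiv), 2,6-di-tert-butyl-4-methylpyridine (3 equiv), CH2Cl2, −40 → 0 °C, dark
Reagents that add atoms: none
Why: AgBF4 (monovalent silver as halophile) ionises the C1–Br bond in concert with a 1,2-shift of C8 from C9 to C1 through the half-chair in which C1–Br and C9–C8 are trans-diaxial, the carbinol oxygen supplying the electrons and ending as the C9 ketone, so that a discrete α-keto carbocation is avoided. The closest known reaction type is the silver-promoted semipinacol (halohydrin) rearrangement of a tertiary carbinol next to a tertiary halide, and the same enlargement of fused hydroxy vinylogous esters is known with a trivalent-iodine leaving group on C1. The new ring C9–C1–C8–C7–C6–C5 is closed by ring expansion of the cyclopentane from five to six members (a 1,2-alkyl shift, not an end-to-end cyclisation), and the cis ring fusion delivers C8 to the face of C1 that already holds the C5–C6 bridge, which is what the bridged bicyclo[3.3.1]nonane demands. C1 is the one new stereocentre and is formed with inversion, so it is fixed by the bromide configuration set in step 13; because Br and OH are syn, backside displacement by oxygen to an oxirane is geometrically impossible. The step needs migration of C8 in preference to the ring bond C9–C5 and to capture by the prenyl alkenes: C8 is fully substituted and anti to the leaving group, C5 is gauche to it and carries the electron-poor C4, and the hindered pyridine removes HBF4 before it can protonate the alkenes or the enol ether.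

Step 15
Reactants: 31 3,4-dihydroxybenzoic acid
Product: 32 tert-butyldimethylsilyl 3,4-bis[(tert-butyldimethylsilyl)oxy]benzoate
Conditions: tBuMe2SiCl (3.3 equiv), imidazole, DMF, rt
Reagents that add atoms: tert-butyl(chloro)dimethylsilane, CC(C)(C)[Si](C)(C)Cl
Why: Silylation of both phenols and of the carboxylic acid with a silyl chloride and imidazole.

Step 16
Reactants: 32 tris-silylated 3,4-dihydroxybenzoic acid
Product: 33 3,4-bis[(tert-butyldimethylsilyl)oxy]benzoyl chloride
Conditions: (COCl)2, DMF (cat.), CH2Cl2, 0 °C → rt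
Reagents that add atoms: oxalyl chloride, O=C(Cl)C(Cl)=O
Why: A silyl ester is converted directly into the acid chloride by oxalyl chloride and catalytic DMF (chloroiminium activation) under neutral conditions that leave the aryl silyl ethers intact.

Step 17
Reactants: 30 bicyclic vinylogous methyl ester; 33 3,4-bis[(tert-butyldimethylsilyl)oxy]benzoyl chloride
Product: 35 3-{3,4-bis[(tert-butyldimethylsilyl)oxy]benzoyl}-4-methoxy-8,8-dimethyl-7-geranyl-1,5-diprenylbicyclo[3.3.1]non-3-ene-2,9-dione, via C3 vinyllithium 34 (not isolated)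
Conditions: lithium 2,2,6,6-tetramethylpiperidide, THF, −78 °C; then 33, −78 → −40 °C
Reagents that add atoms: none
Why: With both bridgeheads quaternary the only acidic hydrogen is the vinylic C3–H between the carbonyl and the methoxy-bearing carbon, so directed vinyl lithiation followed by C-acylation with the acid chloride installs the aroyl group without touching a stereocentre.

Step 18
Reactants: 35 silyl-protected C3-aroyl vinylogous ester
Product: 36 3-(3,4-dihydroxybenzoyl)-4-methoxy-8,8-dimethyl-7-geranyl-1,5-diprenylbicyclo[3.3.1]non-3-ene-2,9-dione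
Conditions: Et3N·3HF, THF, rt
Reagents that add atoms: none
Why: Fluoride-mediated cleavage of the two aryl silyl ethers under buffered conditions that should leave the methyl enol ether, the ketones and the alkenes unchanged.

Step 19
Reactants: 36 O-methyl oblongifolin B
Product: 37 oblongifolin B
Conditions: LiCl, DMSO, 120 °C, argon; then 1 M HCl
Reagents that add atoms: none
Why: SN2 demethylation by chloride at the methyl group of the C3-acylated vinylogous ester, a good leaving group as the stabilised triketone enolate, frees the enol without affecting any stereocentre.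

**Compound list**

1 | 5-bromo-2-methylpent-2-ene | CC(C)=CCCBr | starting material
2 | 6-methylhept-5-en-1-yne | CC(C)=CCCC#C | intermediate
3 | [(1E)-2,6-dimethylhepta-1,5-dien-1-yl]dimethylalumane | CC(C)=CCC/C(C)=C/[Al](C)C | intermediate (not isolated)
4 | (1E)-1-iodo-2,6-dimethylhepta-1,5-diene | CC(C)=CCC/C(C)=C/I | intermediate
5 | 2-methylcyclopent-2-en-1-one | CC1=CCCC1=O | starting material
6 | (chloromethyl)dimethyl(propan-2-yloxy)silane | CC(C)O[Si](C)(C)CCl | starting material
7 | chlorido{[dimethyl(propan-2-yloxy)silyl]methyl}magnesium | CC(C)O[Si](C)(C)C[Mg]Cl | intermediate (not isolated)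
8 | chloromagnesium (3R)-3-{[dimethyl(propan-2-yloxy)silyl]methyl}-2-methylcyclopent-1-en-1-olate | CC(C)O[Si](C)(C)C[C@@H]1CCC(O[Mg]Cl)=C1C | intermediate (not isolated)
9 | (3R)-3-{[dimethyl(propan-2-yloxy)silyl]methyl}-2,2-dimethylcyclopentan-1-one | CC(C)O[Si](C)(C)C[C@@H]1CCC(=O)C1(C)C | intermediate
10 | (3R)-3-(hydroxymethyl)-2,2-dimethylcyclopentan-1-one | OC[C@@H]1CCC(=O)C1(C)C | intermediate
11 | (3R)-3-(iodomethyl)-2,2-dimethylcyclopentan-1-one | IC[C@@H]1CCC(=O)C1(C)C | intermediate
12 | {[(1R)-2,2-dimethyl-3-oxocyclopentyl]methyl}(iodido)zinc | I[Zn]C[C@@H]1CCC(=O)C1(C)C | intermediate (not isolated)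
13 | (3S)-3-[(2E)-3,7-dimethylocta-2,6-dien-1-yl]-2,2-dimethylcyclopentan-1-one | CC(C)=CCC/C(C)=C/C[C@@H]1CCC(=O)C1(C)C | intermediate
14 | 1-bromo-3-methylbut-2-ene (prenyl bromide) | CC(C)=CCBr | starting material
15 | lithium enolate of 13 (C9–O–Li, C9=C5) | CC(C)=CCC/C(C)=C/C[C@@H]1CC=C(O[Li])C1(C)C | intermediate (not isolated)
16 | 3-geranyl-2,2-dimethyl-5-prenylcyclopentan-1-one (C7 as in 13; both C5 epimers) | CC(C)=CCC/C(C)=C/C[C@@H]1CC(CC=C(C)C)C(=O)C1(C)C | intermediate
17 | 1-[(trimethylsilyl)ethynyl]-1,2-benziodoxol-3(1H)-one | C[Si](C)(C)C#CI1OC(=O)c2ccccc12 | starting material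
18 | potassium enolate of 16 (C9–O–K, C9=C5) | CC(C)=CCC/C(C)=C/C[C@@H]1CC(CC=C(C)C)=C(O[K])C1(C)C | intermediate (not isolated)
19 | 5-ethynyl-3-geranyl-2,2-dimethyl-5-prenylcyclopentan-1-one (C7 as in 13; ethynyl trans, prenyl cis to geranyl) | CC(C)=CCC/C(C)=C/C[C@@H]1C[C@@](CC=C(C)C)(C#C)C(=O)C1(C)C | intermediate
20 | N-methoxy-N-methylacetamide | CON(C)C(C)=O | starting material
21 | lithium enolate of 20 | C=C(O[Li])N(C)OC | intermediate (not isolated)
22 | N-methoxy-N,5-dimethylhex-4-enamide | CON(C)C(=O)CCC=C(C)C | intermediate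
23 | lithium acetylide of 19 | CC(C)=CCC/C(C)=C/C[C@@H]1C[C@@](CC=C(C)C)(C#C[Li])C(=O)C1(C)C | intermediate (not isolated)
24 | 3-geranyl-2,2-dimethyl-5-(7-methyl-3-oxooct-6-en-1-yn-1-yl)-5-prenylcyclopentan-1-one (stereocentres as in 19) | CC(C)=CCC/C(C)=C/C[C@@H]1C[C@@](CC=C(C)C)(C#CC(=O)CCC=C(C)C)C(=O)C1(C)C | intermediate
25 | 3-geranyl-5-[(1E)-1-methoxy-7-methyl-3-oxoocta-1,6-dien-1-yl]-2,2-dimethyl-5-prenylcyclopentan-1-one (stereocentres as in 19) | CC(C)=CCC/C(C)=C/C[C@@H]1C[C@@](CC=C(C)C)(/C(OC)=C\C(=O)CCC=C(C)C)C(=O)C1(C)C | intermediate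
26 | lithium C1=C2 enolate of 25 | CC(C)=CCC/C(C)=C/C[C@@H]1C[C@@](CC=C(C)C)(/C(OC)=C\C(O[Li])=CCC=C(C)C)C(=O)C1(C)C | intermediate (not isolated)
27 | cis-fused ketol 7a-hydroxy-4-methoxy-1,1-dimethyl-2-geranyl-3a,7-diprenyl-1,2,3,3a,7,7a-hexahydro-6H-inden-6-one (C9 OH cis to C5 prenyl; C7 geranyl cis to C5 prenyl; both C1 epimers) | CC(C)=CCC/C(C)=C/C[C@@H]1C[C@@]2(CC=C(C)C)C(OC)=CC(=O)C(CC=C(C)C)[C@@]2(O)C1(C)C | intermediate
28 | dilithium alkoxide enolate of 27 (C9–O–Li; C2–O–Li, C1=C2) | CC(C)=CCC/C(C)=C/C[C@@H]1C[C@@]2(CC=C(C)C)C(OC)=CC(O[Li])=C(CC=C(C)C)[C@@]2(O[Li])C1(C)C | intermediate (not isolated)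
29 | cis-fused bromohydrin 7-bromo-7a-hydroxy-4-methoxy-1,1-dimethyl-2-geranyl-3a,7-diprenyl-1,2,3,3a,7,7a-hexahydro-6H-inden-6-one (C1 Br cis to C9 OH and to C5 prenyl; C7 geranyl cis to C5 prenyl) | CC(C)=CCC/C(C)=C/C[C@@H]1C[C@@]2(CC=C(C)C)C(OC)=CC(=O)[C@@](Br)(CC=C(C)C)[C@@]2(O)C1(C)C | intermediate
30 | 4-methoxy-8,8-dimethyl-7-geranyl-1,5-diprenylbicyclo[3.3.1]non-3-ene-2,9-dione (C7 geranyl equatorial, trans to the C2–C4 bridge) | CC(C)=CCC/C(C)=C/C[C@@H]1C[C@]2(CC=C(C)C)C(=O)[C@@](CC=C(C)C)(C(=O)C=C2OC)C1(C)C | intermediate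
31 | 3,4-dihydroxybenzoic acid | OC(=O)c1ccc(O)c(O)c1 | starting material
32 | tert-butyldimethylsilyl 3,4-bis[(tert-butyldimethylsilyl)oxy]benzoate | CC(C)(C)[Si](C)(C)OC(=O)c1ccc(O[Si](C)(C)C(C)(C)C)c(O[Si](C)(C)C(C)(C)C)c1 | intermediate
33 | 3,4-bis[(tert-butyldimethylsilyl)oxy]benzoyl chloride | CC(C)(C)[Si](C)(C)Oc1ccc(C(Cl)=O)cc1O[Si](C)(C)C(C)(C)C | intermediate
34 | C3-lithio derivative of 30 | CC(C)=CCC/C(C)=C/C[C@@H]1C[C@]2(CC=C(C)C)C(=O)[C@@](CC=C(C)C)(C(=O)C([Li])=C2OC)C1(C)C | intermediate (not isolated)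
35 | 3-{3,4-bis[(tert-butyldimethylsilyl)oxy]benzoyl}-4-methoxy-8,8-dimethyl-7-geranyl-1,5-diprenylbicyclo[3.3.1]non-3-ene-2,9-dione (stereocentres as in 30) | CC(C)=CCC/C(C)=C/C[C@@H]1C[C@]2(CC=C(C)C)C(=O)[C@@](CC=C(C)C)(C(=O)C(C(=O)c3ccc(O[Si](C)(C)C(C)(C)C)c(O[Si](C)(C)C(C)(C)C)c3)=C2OC)C1(C)C | intermediate
36 | 3-(3,4-dihydroxybenzoyl)-4-methoxy-8,8-dimethyl-7-geranyl-1,5-diprenylbicyclo[3.3.1]non-3-ene-2,9-dione (stereocentres as in 30) | CC(C)=CCC/C(C)=C/C[C@@H]1C[C@]2(CC=C(C)C)C(=O)[C@@](CC=C(C)C)(C(=O)C(C(=O)c3ccc(O)c(O)c3)=C2OC)C1(C)C | intermediate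
37 | oblongifolin B | CC(C)=CCC/C(C)=C/C[C@@H]1C[C@]2(CC=C(C)C)C(=O)[C@@](CC=C(C)C)(C(=O)C(C(=O)c3ccc(O)c(O)c3)=C2O)C1(C)C | target

**Step count and risks**

Total step count: 19. Longest linear sequence: 14 steps (steps 3–8, 10–14 and 17–19, from 5 and 6).

Steps most likely to fail:

1. Step 14, together with the facial course of step 13 that feeds it. Ionisation at C1 next to the C2 carbonyl may be slow, so that loss of HBr towards a prenyl CH2, capture of the developing cation by a prenyl alkene, or shift of the ring bond C9–C5 from the other half-chair could compete. Bromination on the wrong face in step 13 would give an epimer that cannot rearrange. The fallback sets out from 19 and leaves C1 unsubstituted. Acylation of acetylide 23 with 20 should give the methyl ynone F1. NaOMe in MeOH should then give the (E)-β-methoxy enone F2, and LiN(iPr)2 should close the cis-fused ketol F3, which has a CH2 group at C1. Oxidative ring expansion with PhI(OAc)2 and KOH in MeOH is the known variant of the same shift: the C1 enolate attacks trivalent iodine, the phenyliodanyl group is the leaving group, and the C1–H iodane can still epimerise to the reactive configuration. It should give the bicyclic vinylogous ester with a bridgehead hydrogen at C1 F4. Bridgehead lithiation with LiN(iPr)2 and alkylation with 14 returns to the route at 30.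

2. Step 8. Transfer of the ethynyl group to the hindered, fully substituted enolate may be slower than decomposition of the iodane, and attack anti to the geranyl group (a 1,3-relationship across the ring) may be only moderately selective. The fallback sets out from 16. LiN(iPr)2 and then diketene (C-acylation at C5, then aldol closure onto C9 in the same flask) should give the cis-fused hydroxy dione F5. Its polyanion (LiN(iPr)2, 3.3 equiv, THF/DMPU) can be alkylated by 14 only at C1, the single γ-position that bears hydrogen, which gives the C1-prenyl hydroxy dione F6. O-Methylation (Me2SO4, K2CO3, acetone) should give 27 together with the C2-methoxy regioisomer F7, which is separated, hydrolysed (aq. HCl, THF) back to F6 and recycled. The route is rejoined at 27.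

3. Step 3. The bulky alkoxysilylmethyl Grignard reagent may add with low enantioselectivity, or the magnesium enolate may resist C-methylation. The fallback sets C7 by substrate control and sets out from 4. 2,2-Dimethylcyclopentane-1,3-dione F8 is desymmetrised by Corey–Bakshi–Shibata reduction to (3S)-3-hydroxy-2,2-dimethylcyclopentan-1-one F9, silylated (tBuMe2SiCl, imidazole) to the silyl ether F10 and methylenated (Ph3P=CH2) to the exocyclic alkene F11. Hydroboration with 9-BBN anti to the silyloxy group gives the alkylborane F12 (not isolated), which is coupled with 4 (Suzuki–Miyaura, PdCl2(dppf), aq. NaOH) to the cis silyl ether F13; any C7 epimer is removed by chromatography. Bu4NF gives the alcohol F14, and Dess–Martin oxidation returns to the route at 13.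

**Further compounds**

F1 | step 14 | 3-geranyl-2,2-dimethyl-5-(3-oxobut-1-yn-1-yl)-5-prenylcyclopentan-1-one (stereocentres as in 19) | CC(C)=CCC/C(C)=C/C[C@@H]1C[C@@](CC=C(C)C)(C#CC(C)=O)C(=O)C1(C)C
F2 | step 14 | 3-geranyl-5-[(1E)-1-methoxy-3-oxobut-1-en-1-yl]-2,2-dimethyl-5-prenylcyclopentan-1-one | CC(C)=CCC/C(C)=C/C[C@@H]1C[C@@](CC=C(C)C)(/C(OC)=C\C(C)=O)C(=O)C1(C)C
F3 | step 14 | cis-fused ketol 7a-hydroxy-4-methoxy-1,1-dimethyl-2-geranyl-3a-prenyl-1,2,3,3a,7,7a-hexahydro-6H-inden-6-one | CC(C)=CCC/C(C)=C/C[C@@H]1C[C@@]2(CC=C(C)C)C(OC)=CC(=O)C[C@@]2(O)C1(C)C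
F4 | step 14 | 4-methoxy-8,8-dimethyl-7-geranyl-5-prenylbicyclo[3.3.1]non-3-ene-2,9-dione (bridgehead C1–H) | CC(C)=CCC/C(C)=C/C[C@@H]1C[C@]2(CC=C(C)C)C(=O)[C@@H](C(=O)C=C2OC)C1(C)C
F5 | step 8 | cis-fused hydroxy dione 7a-hydroxy-1,1-dimethyl-2-geranyl-3a-prenylhexahydro-1H-indene-4,6-dione | CC(C)=CCC/C(C)=C/C[C@@H]1C[C@@]2(CC=C(C)C)C(=O)CC(=O)C[C@@]2(O)C1(C)C
F6 | step 8 | cis-fused hydroxy dione 7a-hydroxy-1,1-dimethyl-2-geranyl-3a,7-diprenylhexahydro-1H-indene-4,6-dione (C1 epimers) | CC(C)=CCC/C(C)=C/C[C@@H]1C[C@@]2(CC=C(C)C)C(=O)CC(=O)C(CC=C(C)C)[C@@]2(O)C1(C)C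
F7 | step 8 | C2-methoxy regioisomer of 27, 7a-hydroxy-6-methoxy-1,1-dimethyl-2-geranyl-3a,7-diprenyl-1,2,3,3a,7,7a-hexahydro-4H-inden-4-one | CC(C)=CCC/C(C)=C/C[C@@H]1C[C@@]2(CC=C(C)C)C(=O)C=C(OC)C(CC=C(C)C)[C@@]2(O)C1(C)C
F8 | step 3 | 2,2-dimethylcyclopentane-1,3-dione | CC1(C)C(=O)CCC1=O
F9 | step 3 | (3S)-3-hydroxy-2,2-dimethylcyclopentan-1-one | O=C1CC[C@H](O)C1(C)C
F10 | step 3 | (3S)-3-[(tert-butyldimethylsilyl)oxy]-2,2-dimethylcyclopentan-1-one | CC(C)(C)[Si](C)(C)O[C@H]1CCC(=O)C1(C)C
F11 | step 3 | tert-butyl{[(1S)-2,2-dimethyl-3-methylidenecyclopentyl]oxy}dimethylsilane | C=C1CC[C@H](O[Si](C)(C)C(C)(C)C)C1(C)C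
F12 | step 3 | 9-{[cis-3-(tert-butyldimethylsilyloxy)-2,2-dimethylcyclopentyl]methyl}-9-borabicyclo[3.3.1]nonane (carbinol carbon S) | C(B1C2CCCC1CCC2)[C@@H]3CC[C@H](O[Si](C)(C)C(C)(C)C)C3(C)C
F13 | step 3 | tert-butyl{[cis-3-geranyl-2,2-dimethylcyclopentyl]oxy}dimethylsilane (carbinol carbon S; C7 as in 13) | CC(C)=CCC/C(C)=C/C[C@@H]1CC[C@H](O[Si](C)(C)C(C)(C)C)C1(C)C
F14 | step 3 | cis-3-geranyl-2,2-dimethylcyclopentan-1-ol (carbinol carbon S; C7 as in 13) | CC(C)=CCC/C(C)=C/C[C@@H]1CC[C@H](O)C1(C)C
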